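Readings and results were generated by integration with made-up constants; the scatter is artificial.

At the same 82 °C, the maple run holds 29.0 times the concentration of product of the ash run at 4.00 min, on 2.08 times the coupling partner and 1.52 times the substrate.

| setting | ash | birch | maple | red | teal | amber | blue |
|---|---|---|---|---|---|---|---|
| substrate | 0.25 M | 0.25 M | 0.38 M | 0.25 M | 0.25 M | 0.25 M | 0.25 M |
| coupling partner | 0.12 M | 0.50 M | 0.25 M | 0.250 M | 0.250 M | 0.250 M | 0.250 M |
| temperature | 82 °C | 110 °C | 82 °C | 95 °C | 70 °C |  | 120 °C |
| remark | run made earlier | run made earlier | run made earlier |  |  | at 70 °C until 2.0 min, from then on at 120 °C |  |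
| time |  |  |  | 2.5 min | 2.5 min | 2.5 min | 2.5 min |

ash run (percent of the substrate charged)

| time / min | product / % | substrate / % |
|---|---|---|
| 0.333 | 0.4 | 99.8 |
| 1.00 | 0 | 99.1 |
| 2.00 | 0 | 99.9 |
| 2.50 | 0 | 99.6 |
| 4.00 | 2.9 | 98.6 |

birch run (percent of the substrate charged)

| time / s | product / % | substrate / % |
|---|---|---|
| 12.0 | 0.2 | 98.6 |
| 25.0 | 10.4 | 89.6 |
| 40.0 | 51.6 | 48.3 |
| 60.0 | 89.5 | 10.3 |

maple run (percent of the substrate charged)

| time / min | product / % | substrate / % |
|---|---|---|
| 0.833 | 1.3 | 100.2 |
| 1.50 | 3.4 | 97.5 |
| 2.50 | 22.6 | 77.7 |
| 3.00 | 38.2 | 61.5 |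
| 4.00 | 55.3 | 43.5 |

(scatter of a reading: 0.5 percentage points)

- a reading or a percentage of product counts all its forms, free or not

- which flask leads in amount of product, in percent of the substrate charged ("all alike" within 1.5 percentage points) (red / teal / amber / blue / all alike)
- how much product is there at the end, in percent of the substrate charged: red
- how much product is there at the end, in percent of the substrate charged: teal
- how much product is there at the end, in percent of the substrate charged: amber
- how much product is there at the end, in percent of the substrate charged: blue

The concentration that sets the order here is the product's. Each run sits flat and then takes off, and product plus substrate stays near the charge, so I write the rate as a constant times substrate, partner and product: autocatalysis. The logarithm of product over substrate then climbs with a slope of that constant times the substrate charge and the partner present, so the slope falls as partner is used. Scaled to the recipe's charges, its slope gives a growth constant of 1.86 min⁻¹ at 82 °C from maple and 5.25 min⁻¹ at 110 °C from birch.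

The charges sit inside an exponent, and that clears the puzzle: at 4.00 min the unslowed exponent is 3.56 in ash and 11.3 in maple.

A straight line in the logarithm against temperature gives 1.19 min⁻¹ at 70 °C and 7.62 min⁻¹ at 120 °C. At 120 °C that makes 0.0910 min the doubling time of the product: ln 2 over the growth constant, while substrate and partner stand near their charges.

Amber tests it. Running the early readings backwards, I get a slow start making 0.00139 min⁻¹ of the charge per minute at 82 °C and 0.00765 min⁻¹ at 110 °C, at the recipe's partner. Carried down to 70 °C, that is 6.72 × 10⁻⁴ min⁻¹, so amber holds about 0.552% at 2.0 min. The hot 0.500 min then holds 5.50 doublings, which would reach 24.9%. Growth falls with the square of what is left, so I commit to about 14.0%.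

The forecast names blue as leader, with red 55%, teal 1.5%, amber 48% (range 22% to 70%) and blue 87%. Its ground for amber differs from mine: “2 min at 70 °C uses about 80% of induction, leaving about 0.38 min of reaction at 120 °C”.

The flasks give red 46.7%, teal 0.701%, amber 15.8% and blue 90.5%, and blue leads.

    substrate + coupling partner + product → 2 product (k = 0.300 M⁻² s⁻¹, Ea = 42.0 kJ mol⁻¹)
    substrate + coupling partner → product (k = 3.40 × 10⁻⁵ M⁻¹ s⁻¹, Ea = 75.0 kJ mol⁻¹)
    crystals ⇌ product, rate k3*(cs3 - [product]) while solid is left; crystals form when [product] > cs3 (solubility = 0.200 M, k = 0.0900 s⁻¹)
    (constants at 70 °C)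

Amber climbs from 0.382% at 2.00 min to 15.8%, one doubling per 0.0932 min against the 0.0910 min carried. Teal goes from 0.139% at 1.25 min to 0.701%, one doubling per 0.536 min against 0.582 min reckoned for 70 °C. In blue at 0.940 min, the half-life of substrate by the product-aided step is 0.38 min, against 88 min by the plain step. At 2.50 min the product-aided step uses substrate 410 times as fast as the plain one.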